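Its constants stand for no real mixture; the run is a simulation.

At any moment dissolved substrate has two ways out, into side product by meeting itself and into target by meeting partner, and this flask turns on how those two rates compare.

    solid substrate ⇌ dissolved substrate, rate k1*(cs1 - [dissolved substrate]) while solid is left; crystals form when [dissolved substrate] > cs1 (cs1 = 15 mM, k1 = 0.42 h⁻¹)
    dissolved substrate + partner → target (k2 = 0.29 M⁻¹ h⁻¹)
    2 dissolved substrate → side product (k3 = 3.4 M⁻¹ h⁻¹)
    solid product ⇌ target, rate k4*(cs4 - [target]) while solid is left; crystals form when [target] > cs4 (cs4 = 0.21 mM, k4 = 0.37 h⁻¹)
    partner → decomposed reagent (k5 = 0.032 h⁻¹)
    partner + protic impurity → quenched reagent (k6 = 70 M⁻¹ h⁻¹)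

solid substrate 20 mM; partner 3.00 equiv; protic impurity 1.00 mM; time 30 h

1. how much target and solid product together there is at 30 h, in percent of the solid substrate charged
2. concentration of dissolved substrate in solution at 30 h, in percent of saturation

- a species is counted by the solid substrate in it: one side product counts as two
- amounts and yields of target count solid product too
- where a step has two of a species, its rate is k times that concentration squared, and two are used at each turn
- given per volume of solution although it is solid: solid substrate, solid product
- at the start none of the solid substrate is in solution
- dissolved substrate means what is dissolved; the solid is not counted in it
- run time (flask): 30 h

We climb the clocks from the fastest up. Protic impurity meets partner first: against the charged 60.0 mM of partner its half-life is 0.165 h, and it can take hardly any of that partner. The solid feeds the solution on a slower clock of 2.38 h, so dissolved substrate climbs towards its saturation at 15 mM. There its first half-life by dimerisation is 9.80 h, while partner decomposes with a half-life of 22 h and coupling alone would halve dissolved substrate in 40 h, so dimerisation runs faster than coupling.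

We therefore carry the partition ratio, a selectivity factor: the rate at which dissolved substrate goes into side product over the rate at which it goes into target, which is twice the dimerisation constant times c(dissolved substrate) over the coupling constant times c(partner). With dissolved substrate at saturation and partner as charged, this partition ratio is 5.86, well above unity. From the empty solution c(dissolved substrate) first climbs while c(partner) falls, so the ratio starts at zero and rises; once c(dissolved substrate) turns down, both sink and top and bottom drift the same way, and as a rough reckoning we hold the ratio at this one value for the whole run. Target then receives 14.6% of the substrate that reacts.

The forecast gives 13.3% and 26.3%, and says of the crystals: “Crystallisation does not affect this total.” Our figure for target stands above its figure.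

The simulation gives 13.0% and 26.3%, so the forecast stands. The ratio reads 6.0 at 11.3 h beside our 5.86, and after 300 h target and solid product together hold 15.2%. In the neighbouring flask with 80 mM of solid substrate at the same equivalents, partner is charged at 240 mM while saturation stays 15 mM, so the ratio becomes 1.47 and target's share 40.6%. That flask holds 17.0% as target and 31.6% as side product at 30.0 h, which gives target 35.0% of the two.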